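**Plan**

- Retrosynthesis: take off four MOM ethers; cut the ring A aryl–C(=O) bond of the diaryl ketone and put a phenolic OH in its place, the two halves then being held through the formyl carbon as an N-aroylhydrazone; cut that C=N into aldehyde and hydrazide.
- Enabling feature: in ring A the aroyl-bearing carbon is ortho to the formyl-bearing carbon and meta to both hydroxylated carbons. Ring A is therefore a 2,4,6-trioxygenated (phloroglucinol-type) benzaldehyde in which one ortho oxygen has been traded for the acyl group. This is the retron of the Pb(OAc)4 rearrangement of salicylaldehyde N-acylhydrazones (ArOH → ArC(=O)R with loss of N2).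
- Forward, ring B arm: orcinol → bis-MOM ether → monochloride → ortho-lithiation/CO2 → hydrazide.
- Forward, ring A arm: 2,4,6-trihydroxybenzaldehyde → C-prenylation → bis-MOM ether that leaves free only the OH between CHO and prenyl.
- Union and end-game: condensation clips the halves together; the oxidative rearrangement then makes the hindered ketone C–C bond, returns the aldehyde and expels the N–N tether as N2; global MOM removal follows.
- Stereochemistry: none to set; the only stereo-element on the way, the E hydrazone C=N, is consumed in the key step.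

Key step: step 8

Remark: the target has no stereocentre and no configurationally stable axis, so it is one achiral compound and no enantiocontrol is needed.

**Route**

Step 1
Reactants: 1 orcinol (5-methylbenzene-1,3-diol)
Product: 2 1,3-bis(methoxymethoxy)-5-methylbenzene
Conditions: MOMCl (2.4 equiv), i-Pr2NEt (3 equiv), CH2Cl2, 0 °C → rt
Reagents that add atoms: chloromethyl methyl ether (MOMCl) COCCl
Why: Base-mediated O-alkylation of both phenols with the chloromethyl ether (Williamson-type acetal formation) should give the bis-MOM ether, which later serves as the directing group for metalation and as a phenol mask that is stable to Pb(IV).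

Step 2
Reactants: 2 1,3-bis(methoxymethoxy)-5-methylbenzene
Product: 3 2-chloro-1,5-bis(methoxymethoxy)-3-methylbenzene (Cl between CH3 and one OMOM)
Conditions: NCS (1.05 equiv), MeCN, rt → 40 °C
Reagents that add atoms: N-chlorosuccinimide O=C1CCC(=O)N1Cl
Why: Electrophilic aromatic chlorination should occur at the ring position ortho to the methyl group, which is ortho/para-activated by both acetal oxygens and less shielded than the position between the two OMOM groups, and one equivalent of the neutral reagent should stop at the monochloride without harming the acetals.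

Step 3
Reactants: 3 2-chloro-1,5-bis(methoxymethoxy)-3-methylbenzene
Product: 5 3-chloro-2,6-bis(methoxymethoxy)-4-methylbenzoic acid, via aryllithium 4 (not isolated)
Conditions: n-BuLi (1.1 equiv), THF, −20 → 0 °C; CO2 (dry), −78 °C → rt; cold 1 M HCl to pH 3
Reagents that add atoms: carbon dioxide O=C=O
Why: Directed ortho-metalation at the carbon flanked by both OMOM groups (the most acidic ring C–H; the aryl chloride does not exchange with n-BuLi here and is meta to the anion, so no aryne can form) followed by carboxylation should give the 2,6-dioxygenated benzoic acid.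

Step 4
Reactants: 5 3-chloro-2,6-bis(methoxymethoxy)-4-methylbenzoic acid
Product: 7 3-chloro-2,6-bis(methoxymethoxy)-4-methylbenzohydrazide, via acyl imidazolide 6 (not isolated)
Conditions: CDI (1.2 equiv), THF, rt; then added to N2H4·H2O (5 equiv), THF, 0 °C → rt
Reagents that add atoms: hydrazine (used as the hydrate) NN
Why: Activation of the hindered acid as its acyl imidazolide and acyl substitution by an excess of the small α-effect nucleophile hydrazine should give the monoacyl hydrazide, with the MOM ethers and the aryl chloride untouched.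

Step 5
Reactants: 8 2,4,6-trihydroxybenzaldehyde
Product: 9 2,4,6-trihydroxy-3-(3-methylbut-2-en-1-yl)benzaldehyde
Conditions: prenyl bromide (1.0 equiv), DBU (1.1 equiv), THF, 0 °C → rt
Reagents that add atoms: prenyl bromide (1-bromo-3-methylbut-2-ene) CC(C)=CCBr
Why: C-alkylation of the phloroglucinaldehyde anion, a vinylogous acid anion whose soft ring carbon is favoured over oxygen with an amidine base in THF, should give the mono-C-prenyl compound, the two open ring positions being equivalent and the stoichiometry limiting a second alkylation.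

Step 6
Reactants: 9 2,4,6-trihydroxy-3-(3-methylbut-2-en-1-yl)benzaldehyde
Product: 10 2-hydroxy-4,6-bis(methoxymethoxy)-3-(3-methylbut-2-en-1-yl)benzaldehyde
Conditions: MOMCl (2.1 equiv, slow addition), i-Pr2NEt (2.5 equiv), CH2Cl2, 0 °C
Reagents that add atoms: chloromethyl methyl ether (MOMCl) COCCl
Why: Selective O-alkylation should first take the most acidic, non-chelated 4-OH and then, of the two hydrogen-bonded ortho hydroxyls, the one flanked only by H, leaving free the OH wedged between the formyl and prenyl groups, which is the one to be exchanged for the aroyl group.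

Step 7
Reactants: 10 2-hydroxy-4,6-bis(methoxymethoxy)-3-(3-methylbut-2-en-1-yl)benzaldehyde; 7 3-chloro-2,6-bis(methoxymethoxy)-4-methylbenzohydrazide
Product: 11 (E)-N'-{[2-hydroxy-4,6-bis(methoxymethoxy)-3-(3-methylbut-2-en-1-yl)phenyl]methylidene}-3-chloro-2,6-bis(methoxymethoxy)-4-methylbenzohydrazide
Conditions: EtOH, AcOH (cat.), 70 °C
Reagents that add atoms: none
Why: Acid-catalysed condensation of the aldehyde with the terminal NH2 of the hydrazide (acylhydrazone formation) should give the E hydrazone, stabilised by the O–H···N hydrogen bond, and it ties the two halves together through a group that later leaves as N2.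

Step 8
Reactants: 11 (E)-N-aroylhydrazone
Product: 14 2-[3-chloro-2,6-bis(methoxymethoxy)-4-methylbenzoyl]-4,6-bis(methoxymethoxy)-3-(3-methylbut-2-en-1-yl)benzaldehyde, via azo acetate 12 (not isolated), via bridged oxadiazoline 13 (not isolated)
Conditions: Pb(OAc)4 (1.2 equiv), THF, 0 °C → rt
Reagents that add atoms: none
Why: Pb(OAc)4 oxidises the hydrazone N–H to the azo acetate 12; loss of acetate lets the amide oxygen close on the former formyl carbon and the ortho phenolic oxygen close on the former acyl carbon to give the bridged Δ3-1,3,4-oxadiazoline 13, which expels N2 to a benzodioxin-type carbonyl ylide that collapses by migration of the ring carbon from the phenolic oxygen to the former acyl carbon. The net result is exchange of the phenolic OH for the aroyl group with return of the aldehyde, the phenolic oxygen ending as the ketone oxygen on this pathway. The closest known reaction type is the lead tetraacetate rearrangement of o-hydroxyaryl ketone and salicylaldehyde N-acylhydrazones to 1,2-diacylbenzenes and 2-acylbenzaldehydes. The only rings closed are the temporary five-membered oxadiazoline ring and six-membered 1,3-dioxane ring of 13, both by intramolecular O-attack on the oxidised hydrazone carbons and both opened again when N2 leaves, so no ring and no stereocentre of the target is set here. The step needs reaction at a single phenol and rearrangement in preference to 1,3,4-oxadiazole formation or Pb(IV) attack on the electron-rich ring and the prenyl alkene; this is secured because the only free OH is the one ortho to the hydrazone carbon, all other phenols are MOM ethers, and N–H oxidation in THF at 0–20 °C is much faster than attack on a trisubstituted alkene. Because the C–C bond is made by an intramolecular 1,2-shift, the tetra-ortho-substituted ketone arises without any intermolecular addition to a hindered carbonyl group.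

Step 9
Reactants: 14 tetrakis-MOM-protected keto aldehyde
Product: 15 Pestalone E, 2-(3-chloro-2,6-dihydroxy-4-methylbenzoyl)-4,6-dihydroxy-3-(3-methylbut-2-en-1-yl)benzaldehyde
Conditions: aq. HCl (3 M), MeOH–THF, rt → 40 °C
Reagents that add atoms: none
Why: Acid-catalysed solvolysis of the four aryl methoxymethyl acetals (fastest for the three ortho to a carbonyl group) should free the phenols under conditions mild enough to keep the prenyl group from cyclising onto its neighbouring OH, with methanol taking up the formaldehyde unit as dimethoxymethane and the aqueous medium keeping the aldehyde free.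

**Compound list**

1 | orcinol (5-methylbenzene-1,3-diol) | Cc1cc(O)cc(O)c1 | starting material
2 | 1,3-bis(methoxymethoxy)-5-methylbenzene | Cc1cc(OCOC)cc(OCOC)c1 | intermediate
3 | 2-chloro-1,5-bis(methoxymethoxy)-3-methylbenzene | Cc1cc(OCOC)cc(OCOC)c1Cl | intermediate
4 | [3-chloro-2,6-bis(methoxymethoxy)-4-methylphenyl]lithium (formed in situ) | [Li]c1c(OCOC)cc(C)c(Cl)c1OCOC | intermediate
5 | 3-chloro-2,6-bis(methoxymethoxy)-4-methylbenzoic acid | Cc1cc(OCOC)c(C(=O)O)c(OCOC)c1Cl | intermediate
6 | 1-[3-chloro-2,6-bis(methoxymethoxy)-4-methylbenzoyl]imidazole (formed in situ) | Cc1cc(OCOC)c(C(=O)n2ccnc2)c(OCOC)c1Cl | intermediate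
7 | 3-chloro-2,6-bis(methoxymethoxy)-4-methylbenzohydrazide | Cc1cc(OCOC)c(C(=O)NN)c(OCOC)c1Cl | intermediate
8 | 2,4,6-trihydroxybenzaldehyde | O=Cc1c(O)cc(O)cc1O | starting material
9 | 2,4,6-trihydroxy-3-(3-methylbut-2-en-1-yl)benzaldehyde | CC(C)=CCc1c(O)cc(O)c(C=O)c1O | intermediate
10 | 2-hydroxy-4,6-bis(methoxymethoxy)-3-(3-methylbut-2-en-1-yl)benzaldehyde | CC(C)=CCc1c(OCOC)cc(OCOC)c(C=O)c1O | intermediate
11 | (E)-N'-{[2-hydroxy-4,6-bis(methoxymethoxy)-3-(3-methylbut-2-en-1-yl)phenyl]methylidene}-3-chloro-2,6-bis(methoxymethoxy)-4-methylbenzohydrazide | CC(C)=CCc1c(OCOC)cc(OCOC)c(/C=N/NC(=O)c2c(OCOC)cc(C)c(Cl)c2OCOC)c1O | intermediate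
12 | azo acetate: acetoxy[2-hydroxy-4,6-bis(methoxymethoxy)-3-prenylphenyl]methyl 3-chloro-2,6-bis(methoxymethoxy)-4-methylbenzoyl diazene, racemic (formed in situ) | CC(C)=CCc1c(OCOC)cc(OCOC)c(C(OC(C)=O)N=NC(=O)c2c(OCOC)cc(C)c(Cl)c2OCOC)c1O | intermediate
13 | bridged Δ3-1,3,4-oxadiazoline: the former formyl CH and the former acyl carbon are joined by N=N and by the amide oxygen, and the acyl carbon also carries the phenolic oxygen (2,4-azo-bridged 4H-1,3-benzodioxin), racemic (formed in situ) | CC(C)=CCc1c(OCOC)cc(OCOC)c2c1OC1(c3c(OCOC)cc(C)c(Cl)c3OCOC)N=NC2O1 | intermediate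
14 | 2-[3-chloro-2,6-bis(methoxymethoxy)-4-methylbenzoyl]-4,6-bis(methoxymethoxy)-3-(3-methylbut-2-en-1-yl)benzaldehyde | CC(C)=CCc1c(OCOC)cc(OCOC)c(C=O)c1C(=O)c1c(OCOC)cc(C)c(Cl)c1OCOC | intermediate
15 | Pestalone E, 2-(3-chloro-2,6-dihydroxy-4-methylbenzoyl)-4,6-dihydroxy-3-(3-methylbut-2-en-1-yl)benzaldehyde | CC(C)=CCc1c(O)cc(O)c(C=O)c1C(=O)c1c(O)cc(C)c(Cl)c1O | target

**Count and risks**

Total steps: 9. Longest linear sequence: 7 steps (steps 1–4, 7, 8, 9 from orcinol).

Steps most likely to fail:

1. Step 8. The oxidised aldehyde hydrazone may close to a 1,3,4-oxadiazole instead of rearranging. Pb(IV) may attack the electron-rich ring or the allylic position. The 1,2-shift onto the ring carbon crowded by the prenyl group may be slow enough for the N2-free intermediate to decompose.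
Fallback (sets out from 10 and 3, returns at 14): 10 is converted with Tf2O/pyridine (CH2Cl2, 0 °C) into 2-formyl-3,5-bis(methoxymethoxy)-6-(3-methylbut-2-en-1-yl)phenyl trifluoromethanesulfonate F1. NaBH4 (MeOH–THF, 0 °C) reduces the aldehyde to 2-(hydroxymethyl)-3,5-bis(methoxymethoxy)-6-(3-methylbut-2-en-1-yl)phenyl trifluoromethanesulfonate F2. Pd-catalysed carbonylative lactonisation (Pd(OAc)2, dppf, CO, Et3N, DMF, 80 °C) gives the phthalide 4,6-bis(methoxymethoxy)-7-(3-methylbut-2-en-1-yl)isobenzofuran-1(3H)-one F3. Aryllithium 4, made from 3 as in step 3, is added to the lactone carbonyl at −78 °C to give [3-chloro-2,6-bis(methoxymethoxy)-4-methylphenyl][2-(hydroxymethyl)-3,5-bis(methoxymethoxy)-6-(3-methylbut-2-en-1-yl)phenyl]methanone F4, in equilibrium with its lactol. Oxidation of the benzylic alcohol (Dess–Martin periodinane, NaHCO3, CH2Cl2) returns to 14.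

2. Step 6. Discrimination between the two hydrogen-bonded ortho hydroxyls may be poor, or alkylation may run on to the tris-ether, so that the wrong OH is left free for step 8.
Fallback (sets out from 8, returns at 10, and also spares the C-prenylation of step 5): 8 with MOMCl (2.1 equiv)/i-Pr2NEt gives 2-hydroxy-4,6-bis(methoxymethoxy)benzaldehyde F5, the only bis-ether that keeps a chelated OH. O-alkylation with 3-chloro-3-methylbut-1-yne (K2CO3, KI, CuI cat., acetone) gives 2-[(2-methylbut-3-yn-2-yl)oxy]-4,6-bis(methoxymethoxy)benzaldehyde F6. Semi-hydrogenation (H2, Pb-poisoned Pd/CaCO3, quinoline, EtOAc) gives 2-[(2-methylbut-3-en-2-yl)oxy]-4,6-bis(methoxymethoxy)benzaldehyde F7. A thermal aromatic Claisen rearrangement (toluene, 110 °C) moves the allyl unit, with allylic inversion, to the only free ortho carbon and returns to 10 with the regiochemistry fixed by the mechanism.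

3. Step 9. The protic acid may add the freed phenol across the prenyl alkene (chroman formation) or hydrate the alkene, and the acetal next to the prenyl group may cleave incompletely.
Fallback (sets out from 14, returns at 15): instead of protic solvolysis, the acetals are exchanged for silyl ethers under buffered, non-protic conditions (TMSOTf, 2,2′-bipyridyl, CH2Cl2–MeCN, 0 °C) to give 2-[3-chloro-4-methyl-2,6-bis(trimethylsilyloxy)benzoyl]-3-(3-methylbut-2-en-1-yl)-4,6-bis(trimethylsilyloxy)benzaldehyde F8. Neutral hydrolysis of the aryl silyl ethers (H2O–THF, pH 7) then gives 15.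

Further compounds
F1 | step 8 | 2-formyl-3,5-bis(methoxymethoxy)-6-(3-methylbut-2-en-1-yl)phenyl trifluoromethanesulfonate | CC(C)=CCc1c(OCOC)cc(OCOC)c(C=O)c1OS(=O)(=O)C(F)(F)F
F2 | step 8 | 2-(hydroxymethyl)-3,5-bis(methoxymethoxy)-6-(3-methylbut-2-en-1-yl)phenyl trifluoromethanesulfonate | CC(C)=CCc1c(OCOC)cc(OCOC)c(CO)c1OS(=O)(=O)C(F)(F)F
F3 | step 8 | 4,6-bis(methoxymethoxy)-7-(3-methylbut-2-en-1-yl)isobenzofuran-1(3H)-one | CC(C)=CCc1c(OCOC)cc(OCOC)c2c1C(=O)OC2
F4 | step 8 | [3-chloro-2,6-bis(methoxymethoxy)-4-methylphenyl][2-(hydroxymethyl)-3,5-bis(methoxymethoxy)-6-(3-methylbut-2-en-1-yl)phenyl]methanone | CC(C)=CCc1c(OCOC)cc(OCOC)c(CO)c1C(=O)c1c(OCOC)cc(C)c(Cl)c1OCOC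
F5 | step 6 | 2-hydroxy-4,6-bis(methoxymethoxy)benzaldehyde | O=Cc1c(O)cc(OCOC)cc1OCOC
F6 | step 6 | 2-[(2-methylbut-3-yn-2-yl)oxy]-4,6-bis(methoxymethoxy)benzaldehyde | C#CC(C)(C)Oc1cc(OCOC)cc(OCOC)c1C=O
F7 | step 6 | 2-[(2-methylbut-3-en-2-yl)oxy]-4,6-bis(methoxymethoxy)benzaldehyde | C=CC(C)(C)Oc1cc(OCOC)cc(OCOC)c1C=O
F8 | step 9 | 2-[3-chloro-4-methyl-2,6-bis(trimethylsilyloxy)benzoyl]-3-(3-methylbut-2-en-1-yl)-4,6-bis(trimethylsilyloxy)benzaldehyde | CC(C)=CCc1c(O[Si](C)(C)C)cc(O[Si](C)(C)C)c(C=O)c1C(=O)c1c(O[Si](C)(C)C)cc(C)c(Cl)c1O[Si](C)(C)C
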